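## The problem

Talarominine A (17) is a 2,3-disubstituted benzofuran. Benzo ring A carries a methyl group at C4 and a hydroxyl at C6, furan ring B carries a methyl propanoate chain at C2, and C3 is bonded to ring C, a 3,5-dihydroxy-2,4-dimethylphenyl group. There is no stereocentre. The C3–C1' bond is flanked by the C4 methyl, the C2 chain and the C2' methyl, so it is crowded, but no axial configuration is assigned and none has to be controlled. That crowding is the main skeletal difficulty, because it works against joining ring C to a finished benzofuran at C3. Ring C hides a second difficulty: its attachment carbon is meta to both oxygens, so it cannot be introduced as a nucleophile by electrophilic substitution and has to originate from a benzoic acid carbon. The groups at risk are the three phenols (free, they make both rings sensitive to oxidants and to base in air) and the methyl ester, which must survive the unmasking of the phenols or be restored after it. The enabling feature is the atom sequence O1–C7a–C3a–C3: C3 is benzylic to ring A with the oxygen ortho, which is the connectivity of an ortho-quinone methide. The remaining ring atom C2 must then be a nucleophile toward C3 and an electrophile toward O1, which is what a sulfonium ylide carbon offers. Since a 2-alkenyl-2,3-dihydrobenzofuran is an isomer of a 2-alkylbenzofuran, the chain can enter as an acrylate and the oxidation levels balance without a redox reagent.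

## Retrosynthesis

**17 to 16 to 15.** Only oxygen–methyl bonds are touched. Ester 17 is traced to acid 16 and then to the fully methylated benzofuran ester 15. Methyl ethers are chosen because they are the one phenol protection that survives an organolithium, a Friedel–Crafts acylation and hot amidine base earlier in the route. The Lewis acid that removes them also attacks the ester, so the cleavage is driven to the single product 16 and the ester is put back. The forward steps must demethylate exhaustively without harming the furan and then esterify the acid in the presence of three phenols.

**15 to 13.** No skeletal bond is cut. Benzofuran 15 is an isomer of dihydrobenzofuran 13: the hydrogens on C2 and C3 are moved onto the chain through enol ether 14. The neighbouring option, dehydrogenating a dihydrofuran and reducing the alkene separately, would bring an oxidant to two electron-rich rings. The isomerisation needs only base and a trace of acid. Precursor 13 is simpler to make because its heterocycle is sp3 at C2 and C3 and can come from a polar annulation.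

**13 to 7 and 9 (key disconnection).** The C2–C3 and O1–C2 bonds are cut. Cutting C3–C1' instead would demand arylation of a benzofuran at its most hindered carbon. Cutting C3–C3a would need a blocking group to direct the closure. The chosen cut divides the molecule into ortho-hydroxybenzhydrol 7, which holds every aromatic carbon, and the four-carbon sulfonium salt 9, which holds the whole chain. One base has to do two jobs in the forward step: convert 7 into ortho-quinone methide 11 and convert 9 into ylide 10. Ylide 10 must then attack through its sulfur-bearing carbon, and betaine 12 must close by direct displacement.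

**9 to 8.** The carbon–sulfur bond is cut. Salt 9 is one alkylation away from commercial bromide 8.

**7 to 6 to 5.** The carbinol C–H bond is cut (ketone reduction), and before it one oxygen–methyl bond is restored (the phenol ortho to the carbonyl). The ketone serves twice: it is the natural product of the arene union, and its chelating ability marks which of four methyl ethers in 5 is removed. The forward reduction must stop at the alcohol.

**5 to 2 and 3.** The bond between the carbonyl carbon and ring A is cut. This matches the innate polarity of both rings: 3 is nucleophilic at the carbon para to one methoxy group and ortho to the other, and the ring C attachment carbon is an acyl carbon in acid 2. The reverse polarity, a ring C aryl-metal, is not accessible by simple substitution chemistry. The forward acylation must go beside the methyl group of 3 and not between its two methoxy groups.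

**2 to 1.** The C2'–CH3 bond is cut. Acid 1 is commercial and symmetric, with C4 blocked, so an ortho-metalation has no regiochemical choice. The forward step must form the dianion and methylate it once.

## Roads not taken

**Alternative 1:** Ring C is built, not bought. The cut passes through two bonds of ring C, so the ring appears as cyclohexane-1,3-dione A1, formed from benzofuranyl enone A2 and methylmalonate A3. Under alkoxide base the malonate carbon adds to the enone carbon attached to C3; the enolate of the ethyl ketone then acylates on one malonate ester and closes the six-membered ring. Loss of the remaining ester carbon and dehydrogenation would turn A1 into the resorcinol.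
- Merits: the crowded C3–C1' bond is never made by a coupling, and the awkward ring C pattern falls out of the building blocks. The ring C hydroxyls also emerge free, which is better than the chosen plan because that ring needs no ether cleavage.
- Weak points: A2 presupposes a finished 2,3-disubstituted benzofuran with a side chain on C3, so ring B still has to be solved separately. A1 is a diastereomer mixture with a quaternary ester that must be removed. Aromatisation needs an oxidant next to an electron-rich benzofuran. The ring A ether would still need cleaving, so the ester problem of the end game remains.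
- Comparison: against the one real advantage, the chosen plan sets convergence. Both arenes enter complete, ring B closes in one operation from two fragments, no oxidant touches the electron-rich system, and the route is clearly shorter.

**Alternative 2:** Only the C3–C3a bond is formed at the ring-closing stage. Aryloxy ketone A5 is treated with a strong protic or Lewis acid; ring A attacks the activated aryl ketone and water is lost to give benzofuran A4. The bromine at C7 blocks the other position ortho to the ether oxygen and is removed later.
- Merits: a classical closure that delivers the aromatic furan with the saturated propanoate directly. In this respect it is better than the chosen plan, which needs the separate isomerisation of step 7.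
- Weak points: the attacking ring carbon lies beside the C4 methyl and must bond to a ketone carbon bearing the ortho-methylated ring C. The most hindered bond of the molecule is thus made by electrophilic substitution onto a poorly electrophilic ketone. Regiocontrol needs the blocking halogen, which costs two extra operations and a regioselective phenol bromination. A5 requires halogenation next to the ketone of a keto ester and displacement at a secondary carbon by an ortho-substituted phenol. It uses the same acid 2 and the same ether cleavage, so nothing is saved elsewhere.
- Comparison: the chosen plan creates the crowded C3 environment by conjugate addition to a planar, strongly electrophilic quinone methide carbon. Its regiochemistry is fixed by the position of the phenol in 7 without a blocking group, and it is shorter.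

**Alternative 3:** Ring A is built last. The cut is the C5–C6 bond. Furylacetic acid A7, heated with an acid anhydride and its carboxylate salt, would give a ketene whose central carbon bonds to the terminal carbon of the isopropenyl group in a 6π-electrocyclisation. Tautomerisation and O-acylation then give acetate A6.
- Merits: the positions of methyl and oxygen on ring A are fixed by construction. The C6 oxygen appears as an acetate that comes off under mild conditions, which is better than the methyl ether of 15.
- Weak points: A7 is a furan with four different substituents on its four carbons, including the hindered ring C aryl next to the isopropenyl group. Making it regioselectively is at least as hard as making the target benzofuran, and the sequence is long and linear. The ring C ethers still need the harsh final unmasking, under which the advantage of the mild acetate is lost.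
- Comparison: the chosen plan secures the ring A pattern with two ordinary steps (acylation of 3 at its usual site and chelation-controlled demethylation of 5) and stays short and convergent.

Key step: step 6

Assumption: the hindered C3–C1' axis of 17 has no assigned configuration and is treated as stereochemically undefined; compounds 1, 3 and 8 are taken as purchasable.

## Route

Step 1
Reactants: 1 3,5-dimethoxy-4-methylbenzoic acid
Product: 2 3,5-dimethoxy-2,4-dimethylbenzoic acid
Conditions: s-BuLi (2.2 equiv), TMEDA, THF, −78 °C; MeI, −78 °C to rt; aq. HCl
Reagents that add atoms: iodomethane, CI
Why: Directed ortho-metalation of an unprotected benzoic acid: the lithium carboxylate and the flanking methoxy group together direct the base to C2 (C2 and C6 are equivalent, C4 is blocked), and the aryllithium is trapped by MeI. No stereocentre is formed.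

Step 2
Reactants: 2 3,5-dimethoxy-2,4-dimethylbenzoic acid; 3 3,5-dimethoxytoluene
Product: 5 (2,4-dimethoxy-6-methylphenyl)(3,5-dimethoxy-2,4-dimethylphenyl)methanone, via mixed trifluoroacetic anhydride 4 (not isolated)
Conditions: TFAA, CH2Cl2, 0 °C (2 premixed with TFAA); then 3, 0 °C to rt
Reagents that add atoms: none
Why: Friedel–Crafts acylation through the aroyl trifluoroacetate: the acylium equivalent should attack 3 para to one methoxy group and ortho to the other, beside the methyl, which is the usual acylation site of this arene. The product ketone is deactivated, so a single acylation is expected.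

Step 3
Reactants: 5 (2,4-dimethoxy-6-methylphenyl)(3,5-dimethoxy-2,4-dimethylphenyl)methanone
Product: 6 (3,5-dimethoxy-2,4-dimethylphenyl)(2-hydroxy-4-methoxy-6-methylphenyl)methanone
Conditions: BCl3, CH2Cl2, −78 to 0 °C; H2O
Reagents that add atoms: none
Why: Chelation-controlled ether cleavage: BCl3 bridges the ketone oxygen and the ortho methoxy group in a six-membered chelate and cleaves only that ether. The para methoxy group of ring A and the two ring C methoxy groups (meta to the carbonyl) cannot chelate and should remain.

Step 4
Reactants: 6 (3,5-dimethoxy-2,4-dimethylphenyl)(2-hydroxy-4-methoxy-6-methylphenyl)methanone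
Product: 7 2-[(3,5-dimethoxy-2,4-dimethylphenyl)(hydroxy)methyl]-5-methoxy-3-methylphenol (racemic)
Conditions: NaBH4, THF/MeOH, 0 °C to rt; aq. NH4Cl
Reagents that add atoms: none
Why: Hydride reduction of a diaryl ketone to the benzhydrol. The carbinol centre forms as a racemate, which does not matter because it becomes sp2 in step 6; low temperature and a buffered quench protect the labile ortho-hydroxybenzhydrol.

Step 5
Reactants: 8 methyl (E)-4-bromobut-2-enoate
Product: 9 (E)-(4-methoxy-4-oxobut-2-enyl)dimethylsulfonium bromide
Conditions: Me2S, acetone, rt
Reagents that add atoms: dimethyl sulfide, CSC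
Why: SN2 S-alkylation of a sulfide by a primary allylic bromide. The salt should precipitate from acetone with the E alkene unchanged.

Step 6
Reactants: 7 2-[(3,5-dimethoxy-2,4-dimethylphenyl)(hydroxy)methyl]-5-methoxy-3-methylphenol (racemic); 9 (E)-(4-methoxy-4-oxobut-2-enyl)dimethylsulfonium bromide
Product: 13 methyl (E)-3-[(2S*,3R*)-3-(3,5-dimethoxy-2,4-dimethylphenyl)-6-methoxy-4-methyl-2,3-dihydro-1-benzofuran-2-yl]prop-2-enoate (racemic trans isomer; one enantiomer drawn), via sulfonium ylide 10 (not isolated), via ortho-quinone methide 11 (not isolated), via betaine 12 (not isolated)
Conditions: Cs2CO3 (3 equiv), CH2Cl2, rt to 40 °C; 9 (1.5 equiv) added in portions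
Reagents that add atoms: none
Why: Cs2CO3 converts the phenol of 7 into its phenoxide, which expels hydroxide in an E1cB-type 1,4-elimination (helped by the para methoxy group) to give ortho-quinone methide 11, and it deprotonates 9 at the CH2 between sulfur and the alkene to give allylic ylide 10. Ylide 10 adds through its sulfur-bearing carbon to the exocyclic carbon of 11, which restores the aromaticity of ring A and forms the C2–C3 bond in betaine 12. The phenoxide of 12 then displaces dimethyl sulfide at that same carbon, an intramolecular SN2 reaction that closes ring B in the 5-exo-tet mode and forms the O1–C2 bond. The closest known reaction type is the formal [4+1] annulation of in situ generated ortho-quinone methides with sulfonium ylides, which gives trans-2,3-dihydrobenzofurans. The two new stereocentres C2 and C3 are set relative to each other by the substrate alone: betaine formation is reversible and the diastereomer that reaches the anti-periplanar O–C–C–S arrangement with the acrylate and ring C on opposite faces closes faster, so the trans isomer (2S*,3R*) should dominate; there is no absolute control and the product is racemic. Diastereoselectivity is not needed, because both centres become sp2 in step 7. What is needed is attack of the ambident ylide at its alpha and not its gamma carbon and direct rather than allylic displacement in the closure; the higher charge density next to sulfur favours the first, and the second follows because only the direct path gives a five-membered ring while the allylic path would need a seven-membered one. Portionwise addition of 9 keeps the ylide concentration low so that its self-condensation does not outrun formation of 11.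

Step 7
Reactants: 13 methyl (E)-3-[(2S*,3R*)-3-(3,5-dimethoxy-2,4-dimethylphenyl)-6-methoxy-4-methyl-2,3-dihydro-1-benzofuran-2-yl]prop-2-enoate (racemic)
Product: 15 methyl 3-[3-(3,5-dimethoxy-2,4-dimethylphenyl)-6-methoxy-4-methyl-1-benzofuran-2-yl]propanoate, via exocyclic enol ether 14 (not isolated)
Conditions: DBU, toluene, 80–110 °C; aqueous wash; then cat. TsOH·H2O, CH2Cl2, rt
Reagents that add atoms: none
Why: Two consecutive prototropic shifts: DBU removes the C2 hydrogen (gamma to the ester, alpha to oxygen) and the vinylogous enolate is reprotonated at the ester alpha carbon to give enol ether 14, the known base equilibration of gamma-alkoxy enoates toward the enol ether. The doubly benzylic C3 hydrogen then moves to the exocyclic carbon, by base or through the oxocarbenium ion under the acid finish, driven by aromatisation of the furan; both stereocentres of 13 are erased.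

Step 8
Reactants: 15 methyl 3-[3-(3,5-dimethoxy-2,4-dimethylphenyl)-6-methoxy-4-methyl-1-benzofuran-2-yl]propanoate
Product: 16 3-[3-(3,5-dihydroxy-2,4-dimethylphenyl)-6-hydroxy-4-methyl-1-benzofuran-2-yl]propanoic acid
Conditions: BBr3 (excess), CH2Cl2, −78 °C to rt; H2O
Reagents that add atoms: none
Why: Lewis-acid ether cleavage: BBr3 coordinates each methoxy oxygen and bromide removes the methyl group by SN2. The excess reagent cleaves the methyl ester in the same way, so the step is run to the fully demethylated acid as one defined product; any ester that survives converges in step 9.

Step 9
Reactants: 16 3-[3-(3,5-dihydroxy-2,4-dimethylphenyl)-6-hydroxy-4-methyl-1-benzofuran-2-yl]propanoic acid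
Product: 17 methyl 3-[3-(3,5-dihydroxy-2,4-dimethylphenyl)-6-hydroxy-4-methyl-1-benzofuran-2-yl]propanoate (talarominine A)
Conditions: MeOH, cat. H2SO4, 60 °C
Reagents that add atoms: methanol, CO
Why: Fischer esterification: under acid catalysis in methanol only the carboxylic acid is esterified. Phenols are not alkylated under these conditions.

## Compound list

1 | 3,5-dimethoxy-4-methylbenzoic acid | COc1cc(C(=O)O)cc(OC)c1C | starting material
2 | 3,5-dimethoxy-2,4-dimethylbenzoic acid | COc1cc(C(=O)O)c(C)c(OC)c1C | intermediate
3 | 3,5-dimethoxytoluene (1,3-dimethoxy-5-methylbenzene) | COc1cc(C)cc(OC)c1 | starting material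
4 | 3,5-dimethoxy-2,4-dimethylbenzoic trifluoroacetic anhydride (formed in situ; not isolated) | COc1cc(C(=O)OC(=O)C(F)(F)F)c(C)c(OC)c1C | intermediate
5 | (2,4-dimethoxy-6-methylphenyl)(3,5-dimethoxy-2,4-dimethylphenyl)methanone | COc1cc(C)c(C(=O)c2cc(OC)c(C)c(OC)c2C)c(OC)c1 | intermediate
6 | (3,5-dimethoxy-2,4-dimethylphenyl)(2-hydroxy-4-methoxy-6-methylphenyl)methanone | COc1cc(C)c(C(=O)c2cc(OC)c(C)c(OC)c2C)c(O)c1 | intermediate
7 | 2-[(3,5-dimethoxy-2,4-dimethylphenyl)(hydroxy)methyl]-5-methoxy-3-methylphenol (racemic) | COc1cc(C)c(C(O)c2cc(OC)c(C)c(OC)c2C)c(O)c1 | intermediate
8 | methyl (E)-4-bromobut-2-enoate | COC(=O)/C=C/CBr | starting material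
9 | (E)-(4-methoxy-4-oxobut-2-enyl)dimethylsulfonium bromide | C[S+](C)C/C=C/C(=O)OC.[Br-] | intermediate
10 | (E)-1-(dimethylsulfonio)-4-methoxy-4-oxobut-2-en-1-ide, the allylic sulfonium ylide (formed in situ; not isolated) | C[S+](C)[CH-]/C=C/C(=O)OC | intermediate
11 | 6-[(3,5-dimethoxy-2,4-dimethylphenyl)methylidene]-3-methoxy-5-methylcyclohexa-2,4-dien-1-one, the ortho-quinone methide (alkene geometry not defined; formed in situ; not isolated) | O=C1C=C(OC)C=C(C)C1=Cc1cc(OC)c(C)c(OC)c1C | intermediate
12 | 2-[(3E)-1-(3,5-dimethoxy-2,4-dimethylphenyl)-2-(dimethylsulfonio)-5-methoxy-5-oxopent-3-enyl]-5-methoxy-3-methylphenolate, the betaine (diastereomer mixture; formed in situ; not isolated) | COC(=O)/C=C/C([S+](C)C)C(c1c([O-])cc(OC)cc1C)c1cc(OC)c(C)c(OC)c1C | intermediate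
13 | methyl (E)-3-[(2S*,3R*)-3-(3,5-dimethoxy-2,4-dimethylphenyl)-6-methoxy-4-methyl-2,3-dihydro-1-benzofuran-2-yl]prop-2-enoate (racemic trans isomer; one enantiomer drawn) | COC(=O)/C=C/[C@@H]1Oc2cc(OC)cc(C)c2[C@H]1c1cc(OC)c(C)c(OC)c1C | intermediate
14 | methyl 3-[3-(3,5-dimethoxy-2,4-dimethylphenyl)-6-methoxy-4-methyl-1-benzofuran-2(3H)-ylidene]propanoate (racemic; alkene geometry not defined; formed in situ; not isolated) | COC(=O)CC=C1Oc2cc(OC)cc(C)c2C1c1cc(OC)c(C)c(OC)c1C | intermediate
15 | methyl 3-[3-(3,5-dimethoxy-2,4-dimethylphenyl)-6-methoxy-4-methyl-1-benzofuran-2-yl]propanoate | COC(=O)CCc1oc2cc(OC)cc(C)c2c1-c1cc(OC)c(C)c(OC)c1C | intermediate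
16 | 3-[3-(3,5-dihydroxy-2,4-dimethylphenyl)-6-hydroxy-4-methyl-1-benzofuran-2-yl]propanoic acid | OC(=O)CCc1oc2cc(O)cc(C)c2c1-c1cc(O)c(C)c(O)c1C | intermediate
17 | methyl 3-[3-(3,5-dihydroxy-2,4-dimethylphenyl)-6-hydroxy-4-methyl-1-benzofuran-2-yl]propanoate (talarominine A) | COC(=O)CCc1oc2cc(O)cc(C)c2c1-c1cc(O)c(C)c(O)c1C | target

## Step count and risk

Total step count: 9. Longest linear sequence: 8 steps (steps 1, 2, 3, 4, 6, 7, 8, 9); step 5 is a one-step side branch.

**Step 6 (key step).** The most likely failure is that loss of water from 7 under carbonate base lags behind the decay of ylide 10, through self-condensation with salt 9 or O-alkylation of the phenoxide by the sulfonium salt. Attack at the exocyclic carbon, which sits between two ortho-methylated rings, may also be slow. The fallback keeps the annulation and changes how the quinone methide is released. Starting from 7, treatment with p-TolSO2Na in aqueous formic acid exchanges the hydroxyl for a sulfinate leaving group and gives 2-[(3,5-dimethoxy-2,4-dimethylphenyl)(4-methylbenzenesulfonyl)methyl]-5-methoxy-3-methylphenol F1. This sulfone should eliminate sulfinate with Cs2CO3 in CH2Cl2 at room temperature, and the same reaction with 9 rejoins the route at 13.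

**Step 7.** The vinylogous deprotonation may be too slow with an amidine base, or the sequence may stall at enol ether 14. Forcing it with stronger base invites ester condensation or hydrolysis. The fallback replaces the isomerisation by a reduction and an oxidation. Starting from 13, hydrogenation of the acrylate double bond (H2, RhCl(PPh3)3, which should not cleave the allylic C–O bond) gives methyl 3-[(2S*,3R*)-3-(3,5-dimethoxy-2,4-dimethylphenyl)-6-methoxy-4-methyl-2,3-dihydro-1-benzofuran-2-yl]propanoate F2. Dehydrogenation of the dihydrofuran with DDQ in hot dioxane, by hydride abstraction from the doubly benzylic C3, rejoins the route at 15.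

**Step 1.** Lateral lithiation of the newly introduced methyl group followed by a second methylation, or addition of the alkyllithium to the carboxylate, would erode the yield; incomplete metalation would leave 1 that is hard to separate from 2. The fallback uses electrophilic substitution and cross-coupling. Starting from 1, bromination with NBS in MeCN at the only free, doubly activated position gives 2-bromo-3,5-dimethoxy-4-methylbenzoic acid F3. Suzuki–Miyaura methylation with trimethylboroxine (Pd(dppf)Cl2, K2CO3, aqueous dioxane) rejoins the route at 2.

**Step 2.** Acylation between the two methoxy groups of 3, trifluoroacetylation of 3, or sluggish reaction of the ortho-substituted acid would give mixtures. The fallback fixes the regiochemistry before the fragments are joined. Starting from 3, bromination with NBS gives 2-bromo-1,5-dimethoxy-3-methylbenzene F4, which can be purified at this simple stage. Starting from 2, the acid chloride ((COCl)2, cat. DMF) and MeNHOMe·HCl give N,3,5-trimethoxy-N,2,4-trimethylbenzamide F5. Bromine–lithium exchange of F4 with n-BuLi in THF at −78 °C and addition of the aryllithium to F5 rejoins the route at 5.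

**Step 4.** Under the basic reduction conditions the phenoxide deactivates the ketone, and if the reduction is forced the product may lose hydroxide to the quinone methide and be reduced further to the diarylmethane. The fallback masks the phenol during the reduction. Starting from 6, silylation (TBSOTf, 2,6-lutidine) gives [2-(tert-butyldimethylsilyloxy)-4-methoxy-6-methylphenyl](3,5-dimethoxy-2,4-dimethylphenyl)methanone F6. Reduction with LiAlH4 in THF at 0 °C gives [2-(tert-butyldimethylsilyloxy)-4-methoxy-6-methylphenyl](3,5-dimethoxy-2,4-dimethylphenyl)methanol F7 (racemic; silyl migration to the carbinol oxygen would be harmless). Desilylation with TBAF buffered with AcOH rejoins the route at 7.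

## Further compounds

F1 | step 6 | 2-[(3,5-dimethoxy-2,4-dimethylphenyl)(4-methylbenzenesulfonyl)methyl]-5-methoxy-3-methylphenol (racemic) | COc1cc(C)c(C(c2cc(OC)c(C)c(OC)c2C)S(=O)(=O)c2ccc(C)cc2)c(O)c1
F2 | step 7 | methyl 3-[(2S*,3R*)-3-(3,5-dimethoxy-2,4-dimethylphenyl)-6-methoxy-4-methyl-2,3-dihydro-1-benzofuran-2-yl]propanoate (racemic trans isomer; one enantiomer drawn) | COC(=O)CC[C@@H]1Oc2cc(OC)cc(C)c2[C@H]1c1cc(OC)c(C)c(OC)c1C
F3 | step 1 | 2-bromo-3,5-dimethoxy-4-methylbenzoic acid | COc1cc(C(=O)O)c(Br)c(OC)c1C
F4 | step 2 | 2-bromo-1,5-dimethoxy-3-methylbenzene | COc1cc(C)c(Br)c(OC)c1
F5 | step 2 | N,3,5-trimethoxy-N,2,4-trimethylbenzamide | CON(C)C(=O)c1cc(OC)c(C)c(OC)c1C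
F6 | step 4 | [2-(tert-butyldimethylsilyloxy)-4-methoxy-6-methylphenyl](3,5-dimethoxy-2,4-dimethylphenyl)methanone | COc1cc(C)c(C(=O)c2cc(OC)c(C)c(OC)c2C)c(O[Si](C)(C)C(C)(C)C)c1
F7 | step 4 | [2-(tert-butyldimethylsilyloxy)-4-methoxy-6-methylphenyl](3,5-dimethoxy-2,4-dimethylphenyl)methanol (racemic) | COc1cc(C)c(C(O)c2cc(OC)c(C)c(OC)c2C)c(O[Si](C)(C)C(C)(C)C)c1
A1 | alternative 1 | methyl 2-[6-methoxy-2-(3-methoxy-3-oxopropyl)-4-methyl-1-benzofuran-3-yl]-1,5-dimethyl-4,6-dioxocyclohexane-1-carboxylate (diastereomer mixture) | COC(=O)CCc1oc2cc(OC)cc(C)c2c1C1CC(=O)C(C)C(=O)C1(C)C(=O)OC
A2 | alternative 1 | methyl 3-[6-methoxy-4-methyl-3-[(E)-3-oxopent-1-enyl]-1-benzofuran-2-yl]propanoate | CCC(=O)/C=C/c1c(CCC(=O)OC)oc2cc(OC)cc(C)c12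
A3 | alternative 1 | dimethyl 2-methylpropanedioate | COC(=O)C(C)C(=O)OC
A4 | alternative 2 | methyl 3-[7-bromo-3-(3,5-dimethoxy-2,4-dimethylphenyl)-6-methoxy-4-methyl-1-benzofuran-2-yl]propanoate | COC(=O)CCc1oc2c(Br)c(OC)cc(C)c2c1-c1cc(OC)c(C)c(OC)c1C
A5 | alternative 2 | methyl 4-(2-bromo-3-methoxy-5-methylphenoxy)-5-(3,5-dimethoxy-2,4-dimethylphenyl)-5-oxopentanoate (racemic) | COC(=O)CCC(Oc1cc(C)cc(OC)c1Br)C(=O)c1cc(OC)c(C)c(OC)c1C
A6 | alternative 3 | methyl 3-[6-acetoxy-3-(3,5-dimethoxy-2,4-dimethylphenyl)-4-methyl-1-benzofuran-2-yl]propanoate | COC(=O)CCc1oc2cc(OC(C)=O)cc(C)c2c1-c1cc(OC)c(C)c(OC)c1C
A7 | alternative 3 | 2-[4-(3,5-dimethoxy-2,4-dimethylphenyl)-5-(3-methoxy-3-oxopropyl)-3-(prop-1-en-2-yl)furan-2-yl]acetic acid | COC(=O)CCc1oc(CC(=O)O)c(C(C)=C)c1-c1cc(OC)c(C)c(OC)c1C
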